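## Retrosynthetic overview

1. The seven-membered ring is made last: the benzotropolone of 31 is opened to the catechol–pyrogallol biaryl 30 (oxidative closure of C4a–C5, one pyrogallol carbon lost as CO2). The biaryl bond is the later C9–C9a bond, so a Suzuki coupling fixes where both flavans sit, and no tropone is present while arynes, boranes and hydrides are in use.
2. Both pyran rings (rings C) and both phloroglucinol rings (rings A) come off together: bis-chromene 22 ⇒ biaryl bis-enal 13 + two molecules of 3,5-bis(benzyloxy)benzyne (two equivalents of precursor 19). Each aryne takes up the enal oxygen and the enal carbonyl carbon on neighbouring carbons, and each pyran ring then closes by O1–C2 bond formation.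
3. Enabling feature: in each flavan, ring A carries O1 and C4 on the adjacent carbons C8a and C4a, with the C5 oxygen next to C4a. This is the imprint of a 3-alkoxybenzyne, which takes a nucleophile at the carbon remote from OR. C4–C3–C2 of ring C is the carbon chain of an enal whose carbonyl oxygen becomes O1; C2 lies next to C3, so at the C3 ketone level it epimerises and C2/C3 are set afterwards by reductive dynamic kinetic resolution.
4. The two arms differ in oxidation level, so the two C3 carbinols appear one after the other: a 2-methoxy enal (masked C3 ketone) for the flavan that receives the gallate, a plain enal (C3–O by hydroboration, then oxidation) for the other.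
5. Ring order: the two benzene rings of the biaryl are joined (step 7) → rings A and C of both flavans in one operation (step 12) → tropolone ring (step 20).

Key step: step 12

Remark (locants): in the biaryl the catechol-derived ring carries C1 (biaryl bond), C2 (arm 1, later the galloylated flavan) and C4, C5 (oxygens); the pyrogallol-derived ring carries C1′ (biaryl bond), C2′, C3′, C4′ (oxygens) and C5′ (arm 2, later the free flavan).

Remark (isomers): 22 and 23 are mixtures of epimers at both flavan C2 atoms; 24, 26, 27 and 28 are mixtures at the arm 2 C2 atom (27 also at the arm 2 C3 atom). The biaryl axis, with one ortho substituent on each ring, is taken to rotate freely, so no atropisomers are carried.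

Assumption: RuCl[(R,R)-TsDPEN](p-cymene) is taken to be the enantiomer that delivers the (2R,3R) alcohols; should a model flavan-3-one show the opposite sense, the (S,S) complex replaces it in steps 14 and 18 and nothing else changes.

## Route

Step 1
Reactants: 1 3,4-bis(benzyloxy)benzaldehyde
Product: 2 4,5-bis(benzyloxy)-2-bromobenzaldehyde
Conditions: Br2 (1.05 equiv), NaOAc, AcOH, rt
Reagents that add atoms: bromine BrBr
Why: Electrophilic aromatic bromination should go to C6 (para to the 3-benzyloxy group), the usual site for 3,4-dialkoxybenzaldehydes, and NaOAc buffers the HBr so the benzyl ethers survive.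

Step 2
Reactants: 2 4,5-bis(benzyloxy)-2-bromobenzaldehyde; 3 methyl 2-(dimethoxyphosphoryl)-2-methoxyacetate
Product: 4 methyl (Z)-3-[4,5-bis(benzyloxy)-2-bromophenyl]-2-methoxyprop-2-enoate
Conditions: NaH, THF, 0 °C → rt
Reagents that add atoms: none
Why: Horner–Wadsworth–Emmons olefination of the aryl aldehyde should give the 2-methoxycinnamate (Z expected as the major isomer); the alkene geometry is lost in step 12, so either isomer serves.

Step 3
Reactants: 5 2,3,4-trihydroxybenzaldehyde
Product: 6 2,3,4-tris(benzyloxy)benzaldehyde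
Conditions: BnBr (3.5 equiv), K2CO3, DMF, 60 °C
Reagents that add atoms: benzyl bromide BrCc1ccccc1
Why: Williamson etherification of the three phenols leaves the aldehyde untouched.

Step 4
Reactants: 6 2,3,4-tris(benzyloxy)benzaldehyde
Product: 7 2,3,4-tris(benzyloxy)-5-bromobenzaldehyde
Conditions: NBS (1.05 equiv), DMF, 0 °C → rt
Reagents that add atoms: N-bromosuccinimide O=C1CCC(=O)N1Br
Why: Electrophilic aromatic bromination should occur at C5, which is para to the 2-ether, ortho to the 4-ether and meta to CHO, whereas C6 is ortho to CHO and para only to the twisted 3-ether.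

Step 5
Reactants: 7 2,3,4-tris(benzyloxy)-5-bromobenzaldehyde; 8 methyl (triphenylphosphoranylidene)acetate
Product: 9 methyl (E)-3-[2,3,4-tris(benzyloxy)-5-bromophenyl]prop-2-enoate
Conditions: toluene, 90 °C
Reagents that add atoms: none
Why: Wittig olefination with the stabilised ylide should give the E-cinnamate.

Step 6
Reactants: 9 methyl (E)-3-[2,3,4-tris(benzyloxy)-5-bromophenyl]prop-2-enoate
Product: 10 methyl (E)-3-[2,3,4-tris(benzyloxy)-5-(4,4,5,5-tetramethyl-1,3,2-dioxaborolan-2-yl)phenyl]prop-2-enoate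
Conditions: bis(pinacolato)diboron, Pd(dppf)Cl2 (3 mol %), KOAc, 1,4-dioxane, 85 °C
Reagents that add atoms: bis(pinacolato)diboron CC1(C)OB(OC1(C)C)B1OC(C)(C)C(C)(C)O1
Why: Miyaura borylation of the aryl bromide under KOAc tolerates the ester and the 1,2-disubstituted cinnamate alkene.

Step 7
Reactants: 4 methyl (Z)-3-[4,5-bis(benzyloxy)-2-bromophenyl]-2-methoxyprop-2-enoate; 10 methyl (E)-3-[2,3,4-tris(benzyloxy)-5-(4,4,5,5-tetramethyl-1,3,2-dioxaborolan-2-yl)phenyl]prop-2-enoate
Product: 11 biaryl diester (methyl (Z)-2-methoxyprop-2-enoate arm at C2; methyl (E)-prop-2-enoate arm at C5′; benzyloxy groups at C4, C5, C2′, C3′, C4′)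
Conditions: Pd(OAc)2 (5 mol %), SPhos (10 mol %), K3PO4, toluene/H2O (10:1), 80 °C
Reagents that add atoms: none
Why: Suzuki–Miyaura cross-coupling joins the carbons that become C9a and C9 of the benzotropolone, the biaryl phosphine handling the one ortho substituent on each partner; no stereocentre arises.

Step 8
Reactants: 11 biaryl diester
Product: 12 biaryl bis(allylic alcohol) ((Z)-3-hydroxy-2-methoxyprop-1-enyl at C2; (E)-3-hydroxyprop-1-enyl at C5′)
Conditions: iBu2AlH (5 equiv), CH2Cl2, −78 → −20 °C; aq. potassium sodium tartrate (KNaC4H4O6)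
Reagents that add atoms: none
Why: iBu2AlH should reduce both conjugated esters by 1,2-addition to the allylic alcohols, and the near-neutral tartrate work-up spares the enol ether.

Step 9
Reactants: 12 biaryl bis(allylic alcohol)
Product: 13 biaryl bis-enal ((Z)-2-methoxy-3-oxoprop-1-enyl at C2; (E)-3-oxoprop-1-enyl at C5′)
Conditions: MnO2 (activated, excess), CH2Cl2, rt
Reagents that add atoms: none
Why: Allylic oxidation with MnO2 stops at the aldehyde and leaves the enol ether and the benzyl ethers alone.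

Step 10
Reactants: 14 3,5-bis(benzyloxy)phenol
Product: 15 3,5-bis(benzyloxy)-2-bromophenol
Conditions: NBS (1.0 equiv), CH2Cl2, −78 °C → rt
Reagents that add atoms: N-bromosuccinimide O=C1CCC(=O)N1Br
Why: Electrophilic bromination of the phenol should favour the two equivalent ortho positions over C4, which is flanked by two benzyloxy groups; any 4-bromo isomer is removed by chromatography.

Step 11
Reactants: 15 3,5-bis(benzyloxy)-2-bromophenol
Product: 19 3,5-bis(benzyloxy)-2-(trimethylsilyl)phenyl trifluoromethanesulfonate, via aryl trimethylsilyl ether 16 (not isolated), via aryllithium 17 (not isolated), via lithium 2-silylphenoxide 18 (not isolated)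
Conditions: (Me3Si)2NH, THF, 65 °C; evaporate; n-BuLi, THF, −100 → −78 °C; Tf2O, −78 °C → rt
Reagents that add atoms: hexamethyldisilazane C[Si](C)(C)N[Si](C)(C)C; trifluoromethanesulfonic anhydride O=S(=O)(OS(=O)(=O)C(F)(F)F)C(F)(F)F
Why: O-Silylation, bromine–lithium exchange, anionic 1,3 O→C silyl shift (retro-Brook rearrangement) and O-triflation are the standard sequence to an ortho-silylaryl triflate aryne precursor.

Step 12
Reactants: 13 biaryl bis-enal; 19 3,5-bis(benzyloxy)-2-(trimethylsilyl)phenyl trifluoromethanesulfonate (two molar equivalents are built into the product, one per enal arm)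
Product: 22 biaryl bis-chromene (arm 1: 5,7-bis(benzyloxy)-3-methoxy-2H-chromen-2-yl; arm 2: 5,7-bis(benzyloxy)-2H-chromen-2-yl; C2 epimers), via 3,5-bis(benzyloxy)benzyne 20 (not isolated), via bis(ortho-quinone methide) 21 (not isolated)
Conditions: 19 (2.6 equiv in all, added over 6 h), CsF (6 equiv), MeCN/toluene (1:1), rt → 40 °C
Reagents that add atoms: 3,5-bis(benzyloxy)-2-(trimethylsilyl)phenyl trifluoromethanesulfonate (the second equivalent of 19) C[Si](C)(C)c1c(OCc2ccccc2)cc(OCc2ccccc2)cc1OS(=O)(=O)C(F)(F)F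
Why: Fluoride removes the silyl group of 19 and triflate leaves, giving one molecule of aryne 20 for each enal arm; each aldehyde oxygen of 13 adds to the aryne carbon remote from the flanking benzyloxy group (the more distorted, more electrophilic terminus, with the developing negative charge placed beside the inductively withdrawing C–OBn), the aryl anion closes on the carbonyl carbon (formal [2+2]) and 4π ring opening gives the ortho-quinone methide 21, so O1/C8a and C4/C4a are set with the C5 oxygen beside C4a as ring A requires. The 1-oxatriene O=C8a–C4a=C4–C3=C2 then closes each pyran ring by a thermal disrotatory oxa-6π electrocyclisation that forms O1–C2 and restores the aromaticity of ring A. The closest known reaction is the aryne/α,β-unsaturated aldehyde route to 2H-chromenes (aryne–carbonyl [2+2], ring opening, oxa-6π closure), run here on both enal arms in one flask. The new stereocentres at C2 of both pyran rings form without control, which is intended: each lies next to C3 and is reset under catalyst control at the ketone stage in steps 14 and 18. The step needs regioselectivity (O to C8a, C to C4a), secured by the benzyloxy group beside the triple bond, and chemoselectivity for the 6π closure over capture of 21 by a further aryne, secured by the intramolecular closure and the slow addition of 19; the tropolone, which would itself trap arynes, is not yet present because the seven-membered ring is carried as the inert benzyl-protected biaryl.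

Step 13
Reactants: 22 biaryl bis-chromene
Product: 23 arm 1 flavan-3-one (arm 1: 5,7-bis(benzyloxy)-3-oxochroman-2-yl; arm 2 unchanged)
Conditions: 1 M aq. HCl, THF, 0 °C → rt
Reagents that add atoms: water O
Why: Acid-catalysed enol ether hydrolysis (protonation at C4, oxocarbenium ion at C3, water) unmasks the C3 ketone, while the far less basic styrenic alkene of arm 2 should stay intact.

Step 14
Reactants: 23 arm 1 flavan-3-one
Product: 24 arm 1 cis-alcohol (arm 1: (2R,3R)-5,7-bis(benzyloxy)-3-hydroxychroman-2-yl; arm 2 unchanged)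
Conditions: RuCl[(R,R)-TsDPEN](p-cymene) (5 mol %), HCO2H/Et3N (1:1), DMF, 30 °C
Reagents that add atoms: none
Why: Noyori–Ikariya asymmetric transfer hydrogenation with dynamic kinetic resolution: C2–H (α to C=O, benzylic, α to the ring oxygen) epimerises through the enol under Et3N faster than hydride transfer, and the catalyst reduces the (2R)-ketone from the face opposite the 2-aryl group, setting C2 and C3 together as cis-(2R,3R); the arm 2 alkene is not reduced.

Step 15
Reactants: 24 arm 1 cis-alcohol; 25 3,4,5-tris(benzyloxy)benzoic acid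
Product: 26 arm 1 gallate (3,4,5-tris(benzyloxy)benzoate of 24)
Conditions: DCC, DMAP (cat.), CH2Cl2, rt
Reagents that add atoms: none
Why: Steglich esterification acylates the only free hydroxyl with retention at C3.

Step 16
Reactants: 26 arm 1 gallate
Product: 27 arm 2 trans-alcohol (arm 2: 2,3-trans-5,7-bis(benzyloxy)-3-hydroxychroman-2-yl; both antipodal series)
Conditions: BH3·THF, THF, 0 °C → rt; then Me3NO·2H2O, 65 °C
Reagents that add atoms: trimethylamine N-oxide C[N+](C)(C)[O-]
Why: Hydroboration–oxidation places boron at C3 (β to ring A) anti to the 2-aryl group, and the non-basic amine oxide oxidation spares the gallate ester; the stereochemistry formed here is erased in step 17.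

Step 17
Reactants: 27 arm 2 trans-alcohol
Product: 28 arm 2 flavan-3-one (arm 2: 5,7-bis(benzyloxy)-3-oxochroman-2-yl)
Conditions: Dess–Martin periodinane, CH2Cl2, 0 °C → rt
Reagents that add atoms: none
Why: Dess–Martin oxidation of the only free secondary alcohol gives the ketone whose C2 is again epimerisable.

Step 18
Reactants: 28 arm 2 flavan-3-one
Product: 29 fully protected biaryl bis-flavan (arm 2: (2R,3R)-5,7-bis(benzyloxy)-3-hydroxychroman-2-yl)
Conditions: RuCl[(R,R)-TsDPEN](p-cymene) (5 mol %), HCO2H/Et3N (1:1), DMF, 30 °C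
Reagents that add atoms: none
Why: A second Noyori–Ikariya transfer hydrogenation with dynamic kinetic resolution sets C2 and C3 of arm 2 as cis-(2R,3R) by the same epimerisation/face-selective reduction; arm 1 has no acidic C2–H left and is not affected.

Step 19
Reactants: 29 fully protected biaryl bis-flavan
Product: 30 free catechol–pyrogallol biaryl ((2R,3R)-2-{4,5-dihydroxy-2-[2,3,4-trihydroxy-5-((2R,3R)-3,5,7-trihydroxychroman-2-yl)phenyl]phenyl}-5,7-dihydroxychroman-3-yl 3,4,5-trihydroxybenzoate)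
Conditions: H2 (1 atm), Pd(OH)2/C, THF/MeOH (1:1), rt; filtered and concentrated under argon
Reagents that add atoms: none
Why: Hydrogenolysis removes all twelve benzyl ethers, and since no tropolone or alkene is present nothing else is reducible.

Step 20
Reactants: 30 free catechol–pyrogallol biaryl
Product: 31 CNP0217128.1 ((2R,3R)-5,7-dihydroxy-2-{3,4,6-trihydroxy-5-oxo-7-[(2R,3R)-3,5,7-trihydroxychroman-2-yl]-5H-benzo[7]annulen-1-yl}chroman-3-yl 3,4,5-trihydroxybenzoate)
Conditions: horseradish peroxidase (cat.), H2O2 (2.2 equiv, slow addition), acetone/citrate–phosphate buffer pH 5 (1:10), rt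
Reagents that add atoms: none
Why: Proposed new method: the pyrogallol ring, the most easily oxidised ring, should go to its hydroxy-ortho-quinone, the catechol carbon ortho to OH and ortho to the biaryl bond (later C4a) should add to the central quinone carbonyl (later C5) to give a bicyclo[3.2.1]octane, and further oxidation with C–C cleavage should expel the one-carbon bridge (C2′) as CO2 and leave the aromatic tropolone with C9–H, C8–H, C7–flavan and C6–OH in place; the closest known reaction is the intermolecular oxidative condensation of a catechol (as its quinone) with a pyrogallol to a benzotropolone, in which this C–C-linked adduct is the accepted intermediate, and here the preformed biaryl bond fixes the regiochemistry and no stereocentre is touched.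

## Compound list

1 | 3,4-bis(benzyloxy)benzaldehyde | O=Cc1ccc(OCc2ccccc2)c(OCc2ccccc2)c1 | starting material
2 | 4,5-bis(benzyloxy)-2-bromobenzaldehyde | O=Cc1cc(OCc2ccccc2)c(OCc2ccccc2)cc1Br | intermediate
3 | methyl 2-(dimethoxyphosphoryl)-2-methoxyacetate | COC(C(=O)OC)P(=O)(OC)OC | starting material
4 | methyl (Z)-3-[4,5-bis(benzyloxy)-2-bromophenyl]-2-methoxyprop-2-enoate | COC(=O)/C(OC)=C/c1cc(OCc2ccccc2)c(OCc2ccccc2)cc1Br | intermediate
5 | 2,3,4-trihydroxybenzaldehyde | O=Cc1ccc(O)c(O)c1O | starting material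
6 | 2,3,4-tris(benzyloxy)benzaldehyde | O=Cc1ccc(OCc2ccccc2)c(OCc2ccccc2)c1OCc1ccccc1 | intermediate
7 | 2,3,4-tris(benzyloxy)-5-bromobenzaldehyde | O=Cc1cc(Br)c(OCc2ccccc2)c(OCc2ccccc2)c1OCc1ccccc1 | intermediate
8 | methyl (triphenylphosphoranylidene)acetate | COC(=O)C=P(c1ccccc1)(c1ccccc1)c1ccccc1 | starting material
9 | methyl (E)-3-[2,3,4-tris(benzyloxy)-5-bromophenyl]prop-2-enoate | COC(=O)/C=C/c1cc(Br)c(OCc2ccccc2)c(OCc2ccccc2)c1OCc1ccccc1 | intermediate
10 | methyl (E)-3-[2,3,4-tris(benzyloxy)-5-(4,4,5,5-tetramethyl-1,3,2-dioxaborolan-2-yl)phenyl]prop-2-enoate | COC(=O)/C=C/c1cc(B2OC(C)(C)C(C)(C)O2)c(OCc2ccccc2)c(OCc2ccccc2)c1OCc1ccccc1 | intermediate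
11 | biaryl diester: methyl (Z)-3-{4,5-bis(benzyloxy)-2-[2,3,4-tris(benzyloxy)-5-((E)-3-methoxy-3-oxoprop-1-enyl)phenyl]phenyl}-2-methoxyprop-2-enoate | COC(=O)/C(OC)=C/c1cc(OCc2ccccc2)c(OCc2ccccc2)cc1-c1cc(/C=C/C(=O)OC)c(OCc2ccccc2)c(OCc2ccccc2)c1OCc1ccccc1 | intermediate
12 | biaryl bis(allylic alcohol): (Z)-3-{4,5-bis(benzyloxy)-2-[2,3,4-tris(benzyloxy)-5-((E)-3-hydroxyprop-1-enyl)phenyl]phenyl}-2-methoxyprop-2-en-1-ol | OC/C(OC)=C/c1cc(OCc2ccccc2)c(OCc2ccccc2)cc1-c1cc(/C=C/CO)c(OCc2ccccc2)c(OCc2ccccc2)c1OCc1ccccc1 | intermediate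
13 | biaryl bis-enal: (Z)-3-{4,5-bis(benzyloxy)-2-[2,3,4-tris(benzyloxy)-5-((E)-3-oxoprop-1-enyl)phenyl]phenyl}-2-methoxyprop-2-enal | O=C/C(OC)=C/c1cc(OCc2ccccc2)c(OCc2ccccc2)cc1-c1cc(/C=C/C=O)c(OCc2ccccc2)c(OCc2ccccc2)c1OCc1ccccc1 | intermediate
14 | 3,5-bis(benzyloxy)phenol | Oc1cc(OCc2ccccc2)cc(OCc2ccccc2)c1 | starting material
15 | 3,5-bis(benzyloxy)-2-bromophenol | Oc1cc(OCc2ccccc2)cc(OCc2ccccc2)c1Br | intermediate
16 | [3,5-bis(benzyloxy)-2-bromophenoxy]trimethylsilane (not isolated) | C[Si](C)(C)Oc1cc(OCc2ccccc2)cc(OCc2ccccc2)c1Br | intermediate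
17 | [2,4-bis(benzyloxy)-6-(trimethylsilyloxy)phenyl]lithium (not isolated) | C[Si](C)(C)Oc1cc(OCc2ccccc2)cc(OCc2ccccc2)c1[Li] | intermediate
18 | lithium 3,5-bis(benzyloxy)-2-(trimethylsilyl)phenoxide (not isolated) | [Li+].[O-]c1cc(OCc2ccccc2)cc(OCc2ccccc2)c1[Si](C)(C)C | intermediate
19 | 3,5-bis(benzyloxy)-2-(trimethylsilyl)phenyl trifluoromethanesulfonate | C[Si](C)(C)c1c(OCc2ccccc2)cc(OCc2ccccc2)cc1OS(=O)(=O)C(F)(F)F | intermediate
20 | 3,5-bis(benzyloxy)benzyne (not isolated) | C1#CC(OCc2ccccc2)=CC(OCc2ccccc2)=C1 | intermediate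
21 | bis(ortho-quinone methide), drawn with both arms at the quinone methide stage (not isolated) | O=C1C=C(OCc2ccccc2)C=C(OCc2ccccc2)C1=CC(OC)=Cc1cc(OCc2ccccc2)c(OCc2ccccc2)cc1-c1cc(C=CC=C2C(=O)C=C(OCc3ccccc3)C=C2OCc2ccccc2)c(OCc2ccccc2)c(OCc2ccccc2)c1OCc1ccccc1 | intermediate
22 | biaryl bis-chromene: arm 1 = 5,7-bis(benzyloxy)-3-methoxy-2H-chromen-2-yl at C2; arm 2 = 5,7-bis(benzyloxy)-2H-chromen-2-yl at C5′; both C2 epimers of each arm | COC1=Cc2c(OCc3ccccc3)cc(OCc3ccccc3)cc2OC1c1cc(OCc2ccccc2)c(OCc2ccccc2)cc1-c1cc(C2Oc3cc(OCc4ccccc4)cc(OCc4ccccc4)c3C=C2)c(OCc2ccccc2)c(OCc2ccccc2)c1OCc1ccccc1 | intermediate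
23 | as 22 with arm 1 = 5,7-bis(benzyloxy)-3-oxochroman-2-yl (C2 labile) | O=C1Cc2c(OCc3ccccc3)cc(OCc3ccccc3)cc2OC1c1cc(OCc2ccccc2)c(OCc2ccccc2)cc1-c1cc(C2Oc3cc(OCc4ccccc4)cc(OCc4ccccc4)c3C=C2)c(OCc2ccccc2)c(OCc2ccccc2)c1OCc1ccccc1 | intermediate
24 | as 23 with arm 1 = (2R,3R)-5,7-bis(benzyloxy)-3-hydroxychroman-2-yl; arm 2 C2 epimers | O[C@@H]1Cc2c(OCc3ccccc3)cc(OCc3ccccc3)cc2O[C@@H]1c1cc(OCc2ccccc2)c(OCc2ccccc2)cc1-c1cc(C2Oc3cc(OCc4ccccc4)cc(OCc4ccccc4)c3C=C2)c(OCc2ccccc2)c(OCc2ccccc2)c1OCc1ccccc1 | intermediate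
25 | 3,4,5-tris(benzyloxy)benzoic acid | OC(=O)c1cc(OCc2ccccc2)c(OCc2ccccc2)c(OCc2ccccc2)c1 | starting material
26 | 3,4,5-tris(benzyloxy)benzoate of 24 at the arm 1 C3 oxygen | O=C(O[C@@H]1Cc2c(OCc3ccccc3)cc(OCc3ccccc3)cc2O[C@@H]1c1cc(OCc2ccccc2)c(OCc2ccccc2)cc1-c1cc(C2Oc3cc(OCc4ccccc4)cc(OCc4ccccc4)c3C=C2)c(OCc2ccccc2)c(OCc2ccccc2)c1OCc1ccccc1)c1cc(OCc2ccccc2)c(OCc2ccccc2)c(OCc2ccccc2)c1 | intermediate
27 | as 26 with arm 2 = 2,3-trans-5,7-bis(benzyloxy)-3-hydroxychroman-2-yl (both antipodal series at arm 2) | O=C(O[C@@H]1Cc2c(OCc3ccccc3)cc(OCc3ccccc3)cc2O[C@@H]1c1cc(OCc2ccccc2)c(OCc2ccccc2)cc1-c1cc(C2Oc3cc(OCc4ccccc4)cc(OCc4ccccc4)c3CC2O)c(OCc2ccccc2)c(OCc2ccccc2)c1OCc1ccccc1)c1cc(OCc2ccccc2)c(OCc2ccccc2)c(OCc2ccccc2)c1 | intermediate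
28 | as 26 with arm 2 = 5,7-bis(benzyloxy)-3-oxochroman-2-yl (C2 labile) | O=C(O[C@@H]1Cc2c(OCc3ccccc3)cc(OCc3ccccc3)cc2O[C@@H]1c1cc(OCc2ccccc2)c(OCc2ccccc2)cc1-c1cc(C2Oc3cc(OCc4ccccc4)cc(OCc4ccccc4)c3CC2=O)c(OCc2ccccc2)c(OCc2ccccc2)c1OCc1ccccc1)c1cc(OCc2ccccc2)c(OCc2ccccc2)c(OCc2ccccc2)c1 | intermediate
29 | as 26 with arm 2 = (2R,3R)-5,7-bis(benzyloxy)-3-hydroxychroman-2-yl (fully protected biaryl bis-flavan) | O=C(O[C@@H]1Cc2c(OCc3ccccc3)cc(OCc3ccccc3)cc2O[C@@H]1c1cc(OCc2ccccc2)c(OCc2ccccc2)cc1-c1cc([C@H]2Oc3cc(OCc4ccccc4)cc(OCc4ccccc4)c3C[C@H]2O)c(OCc2ccccc2)c(OCc2ccccc2)c1OCc1ccccc1)c1cc(OCc2ccccc2)c(OCc2ccccc2)c(OCc2ccccc2)c1 | intermediate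
30 | (2R,3R)-2-{4,5-dihydroxy-2-[2,3,4-trihydroxy-5-((2R,3R)-3,5,7-trihydroxychroman-2-yl)phenyl]phenyl}-5,7-dihydroxychroman-3-yl 3,4,5-trihydroxybenzoate | O=C(O[C@@H]1Cc2c(O)cc(O)cc2O[C@@H]1c1cc(O)c(O)cc1-c1cc([C@H]2Oc3cc(O)cc(O)c3C[C@H]2O)c(O)c(O)c1O)c1cc(O)c(O)c(O)c1 | intermediate
31 | CNP0217128.1: (2R,3R)-5,7-dihydroxy-2-{3,4,6-trihydroxy-5-oxo-7-[(2R,3R)-3,5,7-trihydroxychroman-2-yl]-5H-benzo[7]annulen-1-yl}chroman-3-yl 3,4,5-trihydroxybenzoate | O=C(O[C@@H]1Cc2c(O)cc(O)cc2O[C@@H]1c1cc(O)c(O)c2c(=O)c(O)c([C@H]3Oc4cc(O)cc(O)c4C[C@H]3O)ccc12)c1cc(O)c(O)c(O)c1 | target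

## Step count and risks

Total step count: 20.
Longest linear sequence: 16 steps (steps 3, 4, 5, 6, 7, 8, 9, then 12 to 20).

Steps most likely to fail:

**Step 20 (Proposed new method).** The hydroxy-ortho-quinone of the pyrogallol ring may be consumed by intermolecular coupling or by over-oxidation (including oxidation of the galloyl ring) faster than the catechol carbon adds to its central carbonyl. The fallback uses known chemistry, the intermolecular oxidative condensation of a catechol flavan with a pyrogallol flavan; it sets out from 1 and 6 (using 3, 19 and 25) and comes back at 31. For the catechol half, aldehyde 1 is olefinated with 3 as in step 2 to methyl (Z)-3-[3,4-bis(benzyloxy)phenyl]-2-methoxyprop-2-enoate F1, reduced with iBu2AlH to (Z)-3-[3,4-bis(benzyloxy)phenyl]-2-methoxyprop-2-en-1-ol F2 and oxidised with MnO2 to (Z)-3-[3,4-bis(benzyloxy)phenyl]-2-methoxyprop-2-enal F3. A single aryne annulation with 19 and CsF, which still closes ring C through O1–C2, should give 5,7-bis(benzyloxy)-2-[3,4-bis(benzyloxy)phenyl]-3-methoxy-2H-chromene F4. Aqueous HCl should give 5,7-bis(benzyloxy)-2-[3,4-bis(benzyloxy)phenyl]chroman-3-one F5, transfer hydrogenation as in step 14 should give (2R,3R)-5,7-bis(benzyloxy)-2-[3,4-bis(benzyloxy)phenyl]chroman-3-ol F6, esterification with 25 and DCC its 3,4,5-tris(benzyloxy)benzoate F7, and hydrogenolysis (−)-epicatechin 3-O-gallate F8. For the pyrogallol half, aldehyde 6 is homologated with (triphenylphosphoranylidene)acetaldehyde to (E)-3-[2,3,4-tris(benzyloxy)phenyl]prop-2-enal F9 and annulated with 19 to 5,7-bis(benzyloxy)-2-[2,3,4-tris(benzyloxy)phenyl]-2H-chromene F10. Hydroboration and oxidation should give trans-5,7-bis(benzyloxy)-2-[2,3,4-tris(benzyloxy)phenyl]chroman-3-ol F11, Dess–Martin oxidation 5,7-bis(benzyloxy)-2-[2,3,4-tris(benzyloxy)phenyl]chroman-3-one F12, reduction as in step 18 (2R,3R)-5,7-bis(benzyloxy)-2-[2,3,4-tris(benzyloxy)phenyl]chroman-3-ol F13, and debenzylation (2R,3R)-2-(2,3,4-trihydroxyphenyl)chromane-3,5,7-triol F14. Finally F8 and F14 are co-oxidised with horseradish peroxidase and H2O2 in aqueous acetone at pH 5; the pyrogallol carbon that is ortho to one hydroxyl and para to another (C5′ of F14) should bond to the quinone of F8, which leads to the connectivity of 31.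

**Step 12 (key step).** The double annulation may stop short, through closure of the aryne–carbonyl zwitterion at the β-carbon of the enal (4H-chromene path) or through capture of the quinone methide by a further aryne in competition with the 6π closure. The fallback sets out from 13 and 14 and comes back at 22: a phenylboronic acid-templated condensation of phenol 14 (two equivalents) with both enal arms of 13 (PhB(OH)2, propionic acid, toluene, reflux with water removal). The boron template directs C-alkylation to the phenol ortho position (C4–C4a bond first), loss of water gives the same quinone methide 21, and the same oxa-6π closure forms O1–C2. This fallback makes no new compound (entry F0).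

**Step 18.** Reduction may outrun C2 epimerisation, or the catalyst may discriminate the faces poorly on the ketone that bears an ortho-substituted 2-aryl group, so that trans or (2S,3S) alcohol accompanies the product. The fallback sets out from 28 and comes back at 29: LiB(s-Bu)3H (L-Selectride) in THF at −78 °C should reduce both C2 epimers of 28 from the face opposite the 2-aryl group (substrate control, 2,3-cis). This gives 29 together with the arm 2 (2S,3S) diastereomer of 29 F15. Because arm 1 is already enantiopure the two are diastereomers and are separated by chromatography; F15 is returned to 28 by Dess–Martin oxidation, where C2 equilibrates under Et3N, and the loop is repeated.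

## Further compounds

F1 | step 20 | methyl (Z)-3-[3,4-bis(benzyloxy)phenyl]-2-methoxyprop-2-enoate | COC(=O)/C(OC)=C/c1ccc(OCc2ccccc2)c(OCc2ccccc2)c1
F2 | step 20 | (Z)-3-[3,4-bis(benzyloxy)phenyl]-2-methoxyprop-2-en-1-ol | OC/C(OC)=C/c1ccc(OCc2ccccc2)c(OCc2ccccc2)c1
F3 | step 20 | (Z)-3-[3,4-bis(benzyloxy)phenyl]-2-methoxyprop-2-enal | O=C/C(OC)=C/c1ccc(OCc2ccccc2)c(OCc2ccccc2)c1
F4 | step 20 | 5,7-bis(benzyloxy)-2-[3,4-bis(benzyloxy)phenyl]-3-methoxy-2H-chromene (racemic) | COC1=Cc2c(OCc3ccccc3)cc(OCc3ccccc3)cc2OC1c1ccc(OCc2ccccc2)c(OCc2ccccc2)c1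
F5 | step 20 | 5,7-bis(benzyloxy)-2-[3,4-bis(benzyloxy)phenyl]chroman-3-one (C2 labile) | O=C1Cc2c(OCc3ccccc3)cc(OCc3ccccc3)cc2OC1c1ccc(OCc2ccccc2)c(OCc2ccccc2)c1
F6 | step 20 | (2R,3R)-5,7-bis(benzyloxy)-2-[3,4-bis(benzyloxy)phenyl]chroman-3-ol | O[C@@H]1Cc2c(OCc3ccccc3)cc(OCc3ccccc3)cc2O[C@@H]1c1ccc(OCc2ccccc2)c(OCc2ccccc2)c1
F7 | step 20 | (2R,3R)-5,7-bis(benzyloxy)-2-[3,4-bis(benzyloxy)phenyl]chroman-3-yl 3,4,5-tris(benzyloxy)benzoate | O=C(O[C@@H]1Cc2c(OCc3ccccc3)cc(OCc3ccccc3)cc2O[C@@H]1c1ccc(OCc2ccccc2)c(OCc2ccccc2)c1)c1cc(OCc2ccccc2)c(OCc2ccccc2)c(OCc2ccccc2)c1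
F8 | step 20 | (−)-epicatechin 3-O-gallate | O=C(O[C@@H]1Cc2c(O)cc(O)cc2O[C@@H]1c1ccc(O)c(O)c1)c1cc(O)c(O)c(O)c1
F9 | step 20 | (E)-3-[2,3,4-tris(benzyloxy)phenyl]prop-2-enal | O=C/C=C/c1ccc(OCc2ccccc2)c(OCc2ccccc2)c1OCc1ccccc1
F10 | step 20 | 5,7-bis(benzyloxy)-2-[2,3,4-tris(benzyloxy)phenyl]-2H-chromene (racemic) | C1=Cc2c(OCc3ccccc3)cc(OCc3ccccc3)cc2OC1c1ccc(OCc2ccccc2)c(OCc2ccccc2)c1OCc1ccccc1
F11 | step 20 | 2,3-trans-5,7-bis(benzyloxy)-2-[2,3,4-tris(benzyloxy)phenyl]chroman-3-ol (racemic) | OC1Cc2c(OCc3ccccc3)cc(OCc3ccccc3)cc2OC1c1ccc(OCc2ccccc2)c(OCc2ccccc2)c1OCc1ccccc1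
F12 | step 20 | 5,7-bis(benzyloxy)-2-[2,3,4-tris(benzyloxy)phenyl]chroman-3-one (C2 labile) | O=C1Cc2c(OCc3ccccc3)cc(OCc3ccccc3)cc2OC1c1ccc(OCc2ccccc2)c(OCc2ccccc2)c1OCc1ccccc1
F13 | step 20 | (2R,3R)-5,7-bis(benzyloxy)-2-[2,3,4-tris(benzyloxy)phenyl]chroman-3-ol | O[C@@H]1Cc2c(OCc3ccccc3)cc(OCc3ccccc3)cc2O[C@@H]1c1ccc(OCc2ccccc2)c(OCc2ccccc2)c1OCc1ccccc1
F14 | step 20 | (2R,3R)-2-(2,3,4-trihydroxyphenyl)chromane-3,5,7-triol | O[C@@H]1Cc2c(O)cc(O)cc2O[C@@H]1c1ccc(O)c(O)c1O
F0 | step 12 | none | none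
F15 | step 18 | arm 2 (2S,3S) diastereomer of 29 | O=C(O[C@@H]1Cc2c(OCc3ccccc3)cc(OCc3ccccc3)cc2O[C@@H]1c1cc(OCc2ccccc2)c(OCc2ccccc2)cc1-c1cc([C@@H]2Oc3cc(OCc4ccccc4)cc(OCc4ccccc4)c3C[C@@H]2O)c(OCc2ccccc2)c(OCc2ccccc2)c1OCc1ccccc1)c1cc(OCc2ccccc2)c(OCc2ccccc2)c(OCc2ccccc2)c1
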